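An hour is what is asked, yet the zeta run stops at 6.00 min, so you must stretch a short record a long way.

| flask | substrate | partner | free catalyst | remark | time |
|---|---|---|---|---|---|
| zeta | 0.010 M (in portions, 2) | 10 mM | 2.8 mM | run made earlier; portions every 8.0 min |  |
| flask | 0.010 M (in portions, 2) | 10.0 mM | 1.4 mM | the portions of substrate follow each other after 8.0 min, the first at the start | 1.0 h |

zeta run (percent of the substrate charged)

| time / min | substrate / % | isomer of the product / % | catalyst intermediate B / % | target / % |
|---|---|---|---|---|
| 0.500 | 49.4 | 0.2 | 0.9 | 0 |
| 1.50 | 48.2 | 0 | 1.3 | 0.5 |
| 3.00 | 46.0 | 0.4 | 1.6 | 1.9 |
| 4.00 | 45.3 | 0.4 | 1.3 | 3.1 |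
| 6.00 | 43.1 | 0.1 | 1.3 | 5.2 |

(readings scatter by 0.3 percentage points)

- the numbers in the tables scatter by 0.3 percentage points (one standard deviation)
- no earlier run changes the charge of free catalyst; that part of a forecast is a guess
- percentages count the whole charge, also what has not yet gone in

- the largest share of what was charged as substrate, at 1.0 h belongs to (target / substrate / catalyst intermediate B / isomer of the product)
- the largest share itself, whichever of these holds it, in percent of the substrate charged

Between 0.500 min and 6.00 min of the zeta run, target rises by 5.2 percentage points while substrate falls by 6.3 points. Divide the one rate by the other and the minutes cancel, leaving a reading of 0.825: call it the yield on conversion, the target gained per point of substrate lost. With that yield held fixed and both portions in, target draws level with substrate once substrate stands at yield/(1+yield) of the charge, here 45.2%. So does this flask fall that far?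

My reckoning takes a first-order constant read from the zeta run, 0.0248 min⁻¹, and scales it with the catalyst charge, which is half that of zeta. Substrate left is then 50.0%. But the readings barely fix the order: a constant rate, scaled the same way, leaves 65.6%. Both lie above the crossing. The worse objection stands: without the scaling, first order leaves 25.1%, below the crossing, and no earlier run changes the catalyst charge to test that scaling. I commit to substrate, somewhere between my two scaled figures.

The forecast says substrate at 58%, on this ground: “I assume rate is proportional to catalyst, which is a guess”. Its figure lies between my two and is its own, equal to neither.

The flask gives substrate at 63.2%, ahead of target at 19.6% and isomer of the product at 16.7%, which is 5.2 points above the forecast.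

    2 free catalyst → spent catalyst (k = 27.0 M⁻¹ min⁻¹)
    substrate + catalyst intermediate A ⇌ catalyst intermediate B (K = 120 M⁻¹, k = 35.0 M⁻¹ min⁻¹)
    target ⇌ isomer of the product (K = 26.0, k = 0.0200 min⁻¹)
    catalyst intermediate B → free catalyst + target (k = 0.680 min⁻¹)
    partner + free catalyst ⇌ catalyst intermediate A (K = 110 M⁻¹, k = 120 M⁻¹ min⁻¹)

The yield on conversion in this flask is 0.533, below the zeta reading, and the flask is not at rest. At 10.0 h substrate is down to 32.3%, isomer of the product is up to 64.5%, target has shrunk to 3.17%, and the yield is 0.0468. So the yield belongs to one moment, and the next flask is taken at the same time. At 1.0 h the yield 0.533 of this flask puts the crossing at 34.8%, and substrate here stands above it. Held over to the neighbour flask with 0.040 M of partner, all else as here, that crossing says target leads if substrate falls below it. In that neighbour flask substrate falls to 30.9%, below the crossing, and target stands at 37.4%, ahead of substrate and of isomer of the product at 30.7%, so target leads there.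

The numbers in the tables stem from a simulated flask with constants of no real substance; noise was put on by code.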